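The runs are calculated with made-up constants; scatter was added.

The precatalyst was a small charge, 0.0100% of the starting material, and the beta flask, followed to 4.00 min, had to be told at 8.0 min.

| setting | beta | theta | flask |
|---|---|---|---|
| starting material | 0.050 M | 0.025 M | 0.050 M |
| second substrate | 0.055 M | 0.055 M | 0.0550 M |
| precatalyst | 5 µM | 5 µM | 5.0 µM |
| remark | the very flask that is asked about, followed so far | run made earlier |  |
| time |  |  | 8.0 min |

| run | time / min | starting material / % | target / % | uncatalysed product / % |
|---|---|---|---|---|
| beta | 0.333 | 99.9 | 0 | 0.4 |
| beta | 0.500 | 99.1 | 0.3 | 0.1 |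
| beta | 0.833 | 99.4 | 0 | 1.3 |
| beta | 1.33 | 98.5 | 0.1 | 1.0 |
| beta | 2.50 | 97.0 | 0.5 | 2.8 |
| beta | 4.00 | 95.2 | 1.4 | 3.4 |
| theta | 1.00 | 99.1 | 0.4 | 0.9 |
| theta | 2.00 | 98.2 | 0 | 2.1 |
| theta | 3.00 | 96.1 | 0.8 | 3.2 |
| theta | 4.00 | 94.6 | 1.5 | 3.8 |
| theta | 5.00 | 93.5 | 2.6 | 4.6 |
| theta | 6.00 | 91.3 | 3.7 | 5.4 |

(scatter of a reading: 0.3 percentage points)

1. at 8.0 min, what has stopped the reaction, if anything has (the second substrate has run out first / forward and back rates have come level / no working catalyst is left / all of the starting material has reacted / it is still moving)
2. share of the starting material used up at 8.0 min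
3. target at 8.0 min, in percent of the starting material charged
4. uncatalysed product at 8.0 min, in percent of the starting material charged

- the numbers in the tables scatter by 0.3 percentage points (one standard deviation)
- the reaction counts as stopped when no species that holds the starting material changes by six tenths of a point or more over the second half of the time

Uncatalysed product rose in a nearly straight line, and as a share of the charge it kept about the same pace in theta, with half the starting material. So I took one quantity from theta's last reading: 111 min is the background lifetime, the time in which this pseudo-first-order route would use the whole charge at the pace read over that run. The asked time is 7.20% of that lifetime, so a straight line caps uncatalysed product at that share. Over the second half of the time the line adds 3.6 percentage points, more than the stopping mark, so I expected a moving flask.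

The target lagged. Scaling beta's last reading with the square of time gave me an upper bound of 5.60%. Continuing its last pace gave a lower bound of 3.80%, provided the catalyst lasted. Conversion was then at most 12.8%. If both reagents fell that far, averaging the background's opening and closing pace gave 6.34%, so conversion was at least 10.1%.

The forecast said it is still moving, with conversion 12.9%, target 6.1% and uncatalysed product 6.8%, adding “nothing suggests equilibrium”. Its uncatalysed product sat inside my bracket, but its target and conversion stood higher than my upper bounds.

The flask gave it is still moving, with conversion 11.1%, target 4.38% and uncatalysed product 6.71%.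

    starting material + second substrate → uncatalysed product (k = 0.00280 M⁻¹ s⁻¹)
    second complex → free enzyme + target (k = 38.0 s⁻¹)
    starting material + free enzyme ⇌ first complex (K = 8.30 M⁻¹, k = 61000 M⁻¹ s⁻¹)
    precatalyst → free enzyme (k = 8.50 × 10⁻⁴ s⁻¹)
    2 free enzyme → spent catalyst (k = 210 M⁻¹ s⁻¹)
    first complex ⇌ loaded enzyme + first product (K = 0.620 M, k = 27.0 s⁻¹)
    second substrate + loaded enzyme ⇌ second complex (K = 16.0 M⁻¹, k = 11000 M⁻¹ s⁻¹)

These three values lay inside my brackets. In the asked flask, with the other amounts and the time held, uncatalysed product at 8.0 min has moved by 5 points at 0.0139 M or 0.0982 M of second substrate. The neighbouring flask held 0.20 M of starting material with the same second substrate, so I kept the cap of 7.20% for it. With 92.2% of its starting material and 71.6% of its second substrate left at 8.0 min, averaging opening and closing pace gives 5.98%, and the neighbouring flask gave 6.12% of uncatalysed product.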